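**Retrosynthetic overview** (C1 = lactone carbonyl, C4 = quaternary ring carbon, C5 and C10 = carbinols, C15 = CH2 on the furan)
1. C13–C14: B-alkyl Suzuki coupling of an (E)-alkenyl iodide with the 9-BBN adduct of 3-vinylfuran; the furan ring is bought, not built.
2. C12=C13 and C10: Zr-catalysed methylalumination/iodination of a homopropargylic alcohol, itself made by catalyst-controlled propargylation of a C1–C10 enal.
3. C4 and the only ring that is formed (the butanolide): chelation-controlled MeMgBr addition to an α-hydroxy-γ-keto ester, followed by lactonisation.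
4. Key C4–C5 bond: asymmetric nitroaldol of a C5 aldehyde with methyl 4-nitrobutanoate, used as the acyl anion of a 4-oxobutanoate (the nitronate carbon becomes the C4 carbonyl after a Nef reaction). This sets C5 and brings in C1–C4 in one step.
5. The C5–C10 aldehyde comes from geranyl acetate by selective ozonolysis. Ring order: butanolide in step 4, preformed furan attached in step 9.

Assumption: the antipodes of the chiral ligand in step 2 and of the phosphoric acid in step 6 are the ones that give 5R and 10S; if a test run shows the opposite sense, the mirror-image catalyst is used and nothing else changes.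

**Step 1**
Reactants: 1 geranyl acetate
Product: 3 (2E)-3-methyl-6-oxohex-2-en-1-yl acetate, via secondary ozonide 2 (not isolated)
Conditions: O3 (1.0 equiv), pyridine (cat.), CH2Cl2, −78 °C; then Me2S, −78 °C → rt
Reagents that add atoms: ozone, [O-][O+]=O
Why: Chemoselective ozonolysis, in which the electron-rich trisubstituted 6,7-olefin reacts much faster than the 2,3-olefin deactivated by the allylic acetate, so one equivalent of ozone and reduction of the ozonide with Me2S give the aldehyde with the E-olefin untouched and no stereocentre involved.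

**Step 2**
Reactants: 3 (2E)-3-methyl-6-oxohex-2-en-1-yl acetate; 4 methyl 4-nitrobutanoate
Product: 5 methyl (5R,8E)-10-acetoxy-5-hydroxy-8-methyl-4-nitrodec-8-enoate (both C4 epimers)
Conditions: Cu(OAc)2·H2O (10 mol%), camphor-derived N-(pyridin-2-ylmethyl)bornan-2-amine ligand (11 mol%), i-Pr2NEt (1 equiv), 4 (5 equiv), MeOH, −40 °C
Reagents that add atoms: none
Why: Catalytic asymmetric Henry (nitroaldol) reaction in which the nitronate of 4 acts as an acyl-anion equivalent of a 4-oxobutanoate, so the new C4–C5 bond joins two carbons that are both carbonyl carbons in the later acyloin, while the chiral divalent copper–aminopyridine complex binds aldehyde and nitronate and shields one aldehyde face to set C5 as R, the C4 epimers being irrelevant because C4 becomes sp2 in step 3.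

**Step 3**
Reactants: 5 methyl (5R,8E)-10-acetoxy-5-hydroxy-8-methyl-4-nitrodec-8-enoate
Product: 8 methyl (5R,8E)-5,10-dihydroxy-8-methyl-4-oxodec-8-enoate, via sodium nitronate 6 (not isolated), via ketimine 7 (not isolated)
Conditions: NaOMe (1.3 equiv), MeOH, 0 °C → rt; then TiCl3 (4 equiv, aq), NH4OAc buffer (pH 5–6), 0 °C → rt
Reagents that add atoms: water, O
Why: Nef reaction in its reductive form, in which NaOMe converts the nitro group fully into its nitronate (which cannot undergo retro-nitroaldol cleavage) and removes the acetate by catalytic transesterification, and trivalent titanium then cleaves the N–O bonds to the ketimine that hydrolyses in the buffer to the C4 ketone, unmasking the former acyl-anion carbon without touching C5.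

**Step 4**
Reactants: 8 methyl (5R,8E)-5,10-dihydroxy-8-methyl-4-oxodec-8-enoate
Product: 10 (5S)-5-[(1R,4E)-1,6-dihydroxy-4-methylhex-4-en-1-yl]-5-methyloxolan-2-one, via open-chain triol ester 9 (not isolated)
Conditions: MeMgBr (3.3 equiv), THF, −78 → −40 °C; aq NH4Cl; then PPTS (cat.), CH2Cl2, rt
Reagents that add atoms: methylmagnesium bromide, C[Mg]Br
Why: Grignard addition under Cram chelate control, in which the magnesium alkoxide of the C5 hydroxyl and the C4 carbonyl form a five-membered chelate, methyl attacks the ketone face anti to the C6 chain (giving 4S from 5R) faster than it attacks the ester, and the tertiary alkoxide then closes the five-membered lactone onto the methyl ester (5-exo-trig acyl substitution).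

**Step 5**
Reactants: 10 (5S)-5-[(1R,4E)-1,6-dihydroxy-4-methylhex-4-en-1-yl]-5-methyloxolan-2-one
Product: 11 (2E,6R)-6-hydroxy-3-methyl-6-[(2S)-2-methyl-5-oxooxolan-2-yl]hex-2-enal
Conditions: MnO2 (15 equiv), CH2Cl2, rt
Reagents that add atoms: none
Why: Chemoselective allylic oxidation with manganese dioxide, which oxidises only the primary allylic C10 alcohol and leaves the saturated secondary C5 alcohol, the lactone and the E-olefin geometry unchanged.

**Step 6**
Reactants: 11 (2E,6R)-6-hydroxy-3-methyl-6-[(2S)-2-methyl-5-oxooxolan-2-yl]hex-2-enal; 12 allenylboronic acid pinacol ester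
Product: 14 (5S)-5-[(1R,4E,6S)-1,6-dihydroxy-4-methylnon-4-en-8-yn-1-yl]-5-methyloxolan-2-one, via O-boryl adduct 13 (not isolated)
Conditions: 12 (1.5 equiv), (S)-TRIP phosphoric acid (10 mol%), 4 Å MS, toluene, 0 °C → rt; aq NaHCO3
Reagents that add atoms: none
Why: Chiral Brønsted-acid-catalysed asymmetric propargylation (allenylboration), in which the phosphoric acid hydrogen-bonds to a boronate oxygen and to the formyl hydrogen and the allenyl group is transferred through a closed six-membered SE2' transition state to one aldehyde face in a 1,2-addition, setting C10 as S by catalyst control with no influence from the remote stereocentres.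

**Step 7**
Reactants: 14 (5S)-5-[(1R,4E,6S)-1,6-dihydroxy-4-methylnon-4-en-8-yn-1-yl]-5-methyloxolan-2-one
Product: 16 (5S)-5-[(1R,4E,6S,8E)-1,6-dihydroxy-9-iodo-4,8-dimethylnona-4,8-dien-1-yl]-5-methyloxolan-2-one, via alkenylalane 15 (not isolated)
Conditions: AlMe3 (5 equiv), Cp2ZrCl2 (25 mol%), H2O (1 equiv), CH2Cl2, −20 °C → rt; then I2, THF, −30 → 0 °C; aq NaHCO3/Na2S2O3
Reagents that add atoms: trimethylaluminium, C[Al](C)C; iodine, II
Why: Negishi zirconium-catalysed carboalumination, in which methyl and aluminium add syn across the terminal alkyne with methyl on the internal carbon and iodinolysis of the alkenyl–aluminium bond with retention gives the E-trisubstituted alkenyl iodide, the two hydroxyls being carried as aluminium alkoxides and the lactone being inert to AlMe3 at this temperature.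

**Step 8**
Reactants: 17 furan-3-carbaldehyde
Product: 18 3-ethenylfuran
Conditions: Ph3PCH3Br, KOtBu, Et2O, 0 °C → rt; filtered through silica and used as a cold solution
Reagents that add atoms: methyltriphenylphosphonium bromide, C[P+](c1ccccc1)(c1ccccc1)c1ccccc1.[Br-]
Why: Wittig methylenation of the aldehyde with the non-stabilised ylide gives the vinylfuran, with no stereochemical issue.

**Step 9**
Reactants: 16 (5S)-5-[(1R,4E,6S,8E)-1,6-dihydroxy-9-iodo-4,8-dimethylnona-4,8-dien-1-yl]-5-methyloxolan-2-one; 18 3-ethenylfuran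
Product: 20 target, via alkylborane 19 (not isolated)
Conditions: 18 (2 equiv), 9-BBN-H, THF, 0 °C → rt; then 16, PdCl2(dppf) (5 mol%), AsPh3, Cs2CO3, DMF–THF–H2O, rt; aq NH4Cl
Reagents that add atoms: none
Why: Hydroboration followed by B-alkyl Suzuki–Miyaura coupling, in which 9-BBN adds anti-Markovnikov to the vinyl group only and the base-activated primary alkylborane transmetallates to the alkenylpalladium iodide formed by oxidative addition of 16 to zerovalent palladium, so reductive elimination forms the C13–C14 bond with retention of the E geometry and leaves the free hydroxyls, the lactone and the furan intact.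

**Compound list**
1 | geranyl acetate, (2E)-3,7-dimethylocta-2,6-dien-1-yl acetate | CC(C)=CCC/C(C)=C/COC(C)=O | starting material
2 | secondary ozonide, (2E)-5-(5,5-dimethyl-1,2,4-trioxolan-3-yl)-3-methylpent-2-en-1-yl acetate | C/C(=C\COC(C)=O)CCC1OOC(C)(C)O1 | intermediate
3 | (2E)-3-methyl-6-oxohex-2-en-1-yl acetate | C/C(=C\COC(C)=O)CCC=O | intermediate
4 | methyl 4-nitrobutanoate | COC(=O)CCC[N+](=O)[O-] | starting material
5 | methyl (5R,8E)-10-acetoxy-5-hydroxy-8-methyl-4-nitrodec-8-enoate (both C4 epimers) | C/C(=C\COC(C)=O)CC[C@@H](O)C(CCC(=O)OC)[N+](=O)[O-] | intermediate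
6 | sodium nitronate, sodium salt of the aci-nitro form of methyl (5R,8E)-5,10-dihydroxy-8-methyl-4-nitrodec-8-enoate | C/C(=C\CO)CC[C@@H](O)C(CCC(=O)OC)=[N+]([O-])[O-].[Na+] | intermediate
7 | ketimine, methyl (5R,8E)-5,10-dihydroxy-4-imino-8-methyldec-8-enoate | C/C(=C\CO)CC[C@@H](O)C(=N)CCC(=O)OC | intermediate
8 | methyl (5R,8E)-5,10-dihydroxy-8-methyl-4-oxodec-8-enoate | C/C(=C\CO)CC[C@@H](O)C(=O)CCC(=O)OC | intermediate
9 | open-chain triol ester, methyl (4S,5R,8E)-4,5,10-trihydroxy-4,8-dimethyldec-8-enoate (in the flask as its bromomagnesium alkoxide) | C/C(=C\CO)CC[C@@H](O)[C@@](C)(O)CCC(=O)OC | intermediate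
10 | (5S)-5-[(1R,4E)-1,6-dihydroxy-4-methylhex-4-en-1-yl]-5-methyloxolan-2-one | C/C(=C\CO)CC[C@@H](O)[C@]1(C)CCC(=O)O1 | intermediate
11 | (2E,6R)-6-hydroxy-3-methyl-6-[(2S)-2-methyl-5-oxooxolan-2-yl]hex-2-enal | C/C(=C\C=O)CC[C@@H](O)[C@]1(C)CCC(=O)O1 | intermediate
12 | allenylboronic acid pinacol ester, 4,4,5,5-tetramethyl-2-(propa-1,2-dien-1-yl)-1,3,2-dioxaborolane | C=C=CB1OC(C)(C)C(C)(C)O1 | starting material
13 | O-boryl adduct, the C6′ pinacol borate of 14 | C/C(=C\[C@@H](OB2OC(C)(C)C(C)(C)O2)CC#C)CC[C@@H](O)[C@]1(C)CCC(=O)O1 | intermediate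
14 | (5S)-5-[(1R,4E,6S)-1,6-dihydroxy-4-methylnon-4-en-8-yn-1-yl]-5-methyloxolan-2-one | C/C(=C\[C@@H](O)CC#C)CC[C@@H](O)[C@]1(C)CCC(=O)O1 | intermediate
15 | alkenylalane, the (E)-9-(dimethylalumanyl)-4,8-dimethylnona-4,8-dienyl analogue of 16 (hydroxyls as aluminium alkoxides in the flask) | C/C(=C\[C@@H](O)C/C(C)=C/[Al](C)C)CC[C@@H](O)[C@]1(C)CCC(=O)O1 | intermediate
16 | (5S)-5-[(1R,4E,6S,8E)-1,6-dihydroxy-9-iodo-4,8-dimethylnona-4,8-dien-1-yl]-5-methyloxolan-2-one | C/C(=C\[C@@H](O)C/C(C)=C/I)CC[C@@H](O)[C@]1(C)CCC(=O)O1 | intermediate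
17 | furan-3-carbaldehyde | O=Cc1ccoc1 | starting material
18 | 3-ethenylfuran | C=Cc1ccoc1 | intermediate
19 | alkylborane, 9-[2-(furan-3-yl)ethyl]-9-borabicyclo[3.3.1]nonane | c1cc(CCB2C3CCCC2CCC3)co1 | intermediate
20 | (5S)-5-[(1R,4E,6S,8E)-11-(furan-3-yl)-1,6-dihydroxy-4,8-dimethylundeca-4,8-dien-1-yl]-5-methyloxolan-2-one | C/C(=C\[C@@H](O)C/C(C)=C/CCc1ccoc1)CC[C@@H](O)[C@]1(C)CCC(=O)O1 | target

**Step count and risks**
Total step count: 9. Longest linear sequence: 8 (steps 1–7 and 9); step 8 is a one-step side branch.

Step 3 is the most exposed step, because it is a Nef reaction on an unprotected β-hydroxy nitro ester; the dangers are retro-nitroaldol loss of the C5 configuration before the nitronate is fully formed and over-reduction of the acyloin by trivalent titanium. The fallback sets out from 5 and returns at 8. The nitro group is reduced only as far as the oxime with SnCl2·2H2O, PhSH and Et3N in MeCN, giving the acetoxy oxime F1. The acetate is removed with K2CO3 in MeOH at 0 °C to give the dihydroxy oxime F2. The oxime is then exchanged onto aqueous glyoxylic acid (NaOAc, THF–H2O, rt), which releases 8 with no reducing metal present once the ketone exists.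

Step 6 is the second risk, because the Brønsted-acid-catalysed propargylation may be slow or less selective on a β,β-disubstituted enal. The fallback sets out from 11 and returns at 16, and sets C10 by a reagent-controlled reduction instead. A Barbier propargylation (Zn, propargyl bromide, THF–aq NH4Cl) gives the epimeric alcohol mixture F3. The conditions of step 7 convert it into the epimeric iodide mixture F4. MnO2 oxidises only the allylic C10 carbinol, giving the enone F5. Corey–Bakshi–Shibata reduction with (R)-2-methyl-CBS-oxazaborolidine and catecholborane (toluene, −78 °C, the alkenyl group acting as the large substituent) then gives 16 with 10S.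

Step 7 is the third risk, because AlMe3 meets a lactone and an allylic aluminium alkoxide. The fallback sets out from 14 and returns at 16 and replaces carboalumination by a copper-catalysed methylboration. CuCl, Xantphos, NaOtBu, B2pin2 and MeI in THF at rt effect syn borylcupration with boron on the terminal carbon, and the alkenylcopper is methylated with retention, giving the alkenylboronate F6. Ipso-iododeboronation with N-iodosuccinimide in MeCN then gives 16 with retention of the E geometry.

**Further compounds**
F1 | step 3 | methyl (5R,8E)-10-acetoxy-5-hydroxy-4-(hydroxyimino)-8-methyldec-8-enoate | C/C(=C\COC(C)=O)CC[C@@H](O)C(CCC(=O)OC)=NO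
F2 | step 3 | methyl (5R,8E)-5,10-dihydroxy-4-(hydroxyimino)-8-methyldec-8-enoate | C/C(=C\CO)CC[C@@H](O)C(CCC(=O)OC)=NO
F3 | step 6 | (5S)-5-[(1R,4E,6RS)-1,6-dihydroxy-4-methylnon-4-en-8-yn-1-yl]-5-methyloxolan-2-one | C/C(=C\C(O)CC#C)CC[C@@H](O)[C@]1(C)CCC(=O)O1
F4 | step 6 | (5S)-5-[(1R,4E,6RS,8E)-1,6-dihydroxy-9-iodo-4,8-dimethylnona-4,8-dien-1-yl]-5-methyloxolan-2-one | C/C(=C\C(O)C/C(C)=C/I)CC[C@@H](O)[C@]1(C)CCC(=O)O1
F5 | step 6 | (5S)-5-[(1R,4E,8E)-1-hydroxy-9-iodo-4,8-dimethyl-6-oxonona-4,8-dien-1-yl]-5-methyloxolan-2-one | C/C(=C\C(=O)C/C(C)=C/I)CC[C@@H](O)[C@]1(C)CCC(=O)O1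
F6 | step 7 | (5S)-5-[(1R,4E,6S,8E)-1,6-dihydroxy-4,8-dimethyl-9-(4,4,5,5-tetramethyl-1,3,2-dioxaborolan-2-yl)nona-4,8-dien-1-yl]-5-methyloxolan-2-one | C/C(=C\[C@@H](O)C/C(C)=C/B2OC(C)(C)C(C)(C)O2)CC[C@@H](O)[C@]1(C)CCC(=O)O1
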